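**Retrosynthetic overview**
1. Feature: in the tetrahydrofuran ring (O1, C2-aryl, C3-CH2O-acyl, C4-benzyl, C5H2) the adjacent stereocentres C3 and C4 carry the branches C2, C3-CH2O, C4-CH2Ar and C5. This is the pattern of Cβ/Cα of a 5-alkoxybutenolide, with C5 as the lactone carbonyl, the C3-CH2O carbon as the acetal carbon and C2 as an aroyl-anion carbon.
2. Late cuts: three O-benzyl groups, the 4-hydroxybenzoate at C3-CH2O, then C2–O1 (benzylic cation taken by the C5 hydroxyl), leading back to an acyclic triol.
3. The triol comes from a keto lactone, and this from its bis(phenylthio)acetal. The key cut removes C2–C3 and C4–CH2Ar together, giving a lithiated O-benzylvanillin dithioacetal, (5S)-(+)-menthyloxybutenolide and a guaiacylmethyl bromide.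
4. Ring order: the butenolide ring comes from furfural, serves only as a stereochemical template and is opened by LiAlH4. The tetrahydrofuran is the only ring made, in step 10.

Key step: step 7

Remark: O1 and C2–C5 denote the tetrahydrofuran of the target, and lactone locants are marked as such. The carbinol centre of 14 is expected as an epimer mixture and is written without configuration, because the ionisation in step 10 erases it.

**Step 1**
Reactants: 1 furfural
Product: 2 5-hydroxyfuran-2(5H)-one (racemic pseudo-acid)
Conditions: O2, hν (visible), rose bengal (disodium 4,5,6,7-tetrachloro-2',4',5',7'-tetraiodofluorescein, cat.), MeOH, 20 °C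
Reagents that add atoms: oxygen, O=O
Why: Dye-sensitised singlet-oxygen [4+2] photooxygenation of the furan, followed in methanol by loss of the formyl carbon as its methyl ester, is the standard entry to this pseudo-acid, whose C5 centre forms racemic and is configurationally labile.

**Step 2**
Reactants: 2 5-hydroxyfuran-2(5H)-one; 3 (+)-menthol, (1S,2R,5S)
Product: 4 (5S)-5-{[(1S,2R,5S)-2-isopropyl-5-methylcyclohexyl]oxy}furan-2(5H)-one
Conditions: (+)-camphor-10-sulfonic acid (cat.), toluene, reflux, azeotropic removal of water; crystallisation from hexanes, −20 °C, mother liquor re-equilibrated with the acid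
Reagents that add atoms: none
Why: In this acid-catalysed pseudo-ester (acetal) formation the acetal centre equilibrates under the acid, and the (5S)-diastereomer of the (+)-menthyl series is the one that crystallises, so crystallisation-driven resolution sets lactone C5.

**Step 3**
Reactants: 5 vanillin
Product: 6 4-benzyloxy-3-methoxybenzaldehyde (O-benzylvanillin)
Conditions: BnBr, K2CO3, DMF, 25 °C
Reagents that add atoms: benzyl bromide, BrCc1ccccc1
Why: This is a Williamson ether synthesis on an acidic phenol with a reactive benzylic halide, and the aldehyde is inert to carbonate.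

**Step 4**
Reactants: 6 O-benzylvanillin
Product: 7 4-benzyloxy-3-methoxybenzaldehyde bis(phenylthio)acetal
Conditions: PhSH (2.1 equiv), BF3·OEt2 (0.1 equiv), CH2Cl2, 0 °C
Reagents that add atoms: thiophenol, Sc1ccccc1
Why: Lewis-acid-catalysed dithioacetalisation of an electron-rich aromatic aldehyde is fast, and the catalytic loading and low temperature spare the aryl benzyl ether.

**Step 5**
Reactants: 6 O-benzylvanillin
Product: 8 (4-benzyloxy-3-methoxyphenyl)methanol
Conditions: NaBH4, MeOH, 0 °C
Reagents that add atoms: none
Why: Borohydride reduction of an aldehyde is reliable, and no other reducible group is present.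

**Step 6**
Reactants: 8 (4-benzyloxy-3-methoxyphenyl)methanol
Product: 9 4-benzyloxy-3-methoxybenzyl bromide
Conditions: PBr3 (0.4 equiv), Et2O, 0 °C; used at once
Reagents that add atoms: phosphorus tribromide, BrP(Br)Br
Why: PBr3 bromination (phosphite ester formation, then displacement by bromide) is mild enough for this labile electron-rich benzylic bromide, which is taken on without storage.

**Step 7**
Reactants: 7 O-benzylvanillin bis(phenylthio)acetal; 4 (5S)-(+)-menthyloxyfuranone; 9 4-benzyloxy-3-methoxybenzyl bromide
Product: 12 (3S,4S,5S)-3-(4-benzyloxy-3-methoxybenzyl)-4-[(4-benzyloxy-3-methoxyphenyl)bis(phenylthio)methyl]-5-[(+)-menthyloxy]dihydrofuran-2(3H)-one (trans,trans), via lithiated dithioacetal 10 (not isolated), via lithium lactone enolate 11 (not isolated)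
Conditions: n-BuLi (1.0 equiv), THF, −78 °C; 4, −78 °C; 9, N,N'-dimethylpropyleneurea (DMPU), −78 → 25 °C; aq NH4Cl
Reagents that add atoms: none
Why: n-BuLi deprotonates 7 to the sulfur-stabilised benzylic carbanion 10, a soft masked aroyl anion that adds 1,4 to butenolide 4 (C2–C3 bond) and leaves lithium enolate 11, which is C-alkylated in an SN2 reaction by the benzylic bromide 9 (C4–CH2Ar bond). The closest known reaction type is the tandem Michael addition/enolate alkylation of lithiated aryl bis(phenylthio)acetals with 5-alkoxybutenolides and benzylic halides, established for dibenzylbutyrolactone lignans. No ring is closed; the lactone ring is carried through unchanged as the stereochemical template. The lactone C4 centre (target C3) is controlled by the acetal centre C5, whose menthyloxy group blocks one face so that 10 enters anti to it, and the lactone C3 centre (target C4) is controlled by the new, very bulky bis(phenylthio)arylmethyl group, which forces 9 onto the opposite enolate face and gives the trans,trans lactone. The step needs 1,4- over 1,2-addition, secured by the charge-delocalised and hindered carbanion, and C-alkylation faster than proton transfer, secured by the reactive benzylic bromide and the DMPU co-solvent. The 3,4-trans lactone relation turns into the 3,4-cis relation of the tetrahydrofuran because target C3 later takes C2 into the ring and leaves the former acetal carbon outside.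

**Step 8**
Reactants: 12 trans,trans dithioacetal lactone
Product: 13 (3S,4S,5S)-3-(4-benzyloxy-3-methoxybenzyl)-4-(4-benzyloxy-3-methoxybenzoyl)-5-[(+)-menthyloxy]dihydrofuran-2(3H)-one
Conditions: HgO (2 equiv), BF3·OEt2 (2 equiv), aq THF, 25 °C
Reagents that add atoms: water, O
Why: Thiophilic hydrolysis of the dithioacetal assisted by divalent mercury is selective for sulfur and leaves lactone, acetal and benzyl ethers intact, and the centre α to the new ketone already holds the favoured trans,trans arrangement.

**Step 9**
Reactants: 13 keto lactone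
Product: 14 (2S,3S)-2-[(4-benzyloxy-3-methoxyphenyl)(hydroxy)methyl]-3-(4-benzyloxy-3-methoxybenzyl)butane-1,4-diol (carbinol epimers)
Conditions: LiAlH4 (excess), THF, 0 °C → reflux; H2O, aq NaOH
Reagents that add atoms: none
Why: Exhaustive LiAlH4 reduction takes the ketone to the carbinol and the acyloxy-acetal lactone to two primary alcohols with release of the auxiliary, without touching C3 and C4, and the configuration of the new carbinol centre is irrelevant.

**Step 10**
Reactants: 14 triol
Product: 15 [(2R,3S,4S)-2-(4-benzyloxy-3-methoxyphenyl)-4-(4-benzyloxy-3-methoxybenzyl)tetrahydrofuran-3-yl]methanol (4,4'-di-O-benzyl-(−)-lariciresinol)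
Conditions: camphor-10-sulfonic acid (0.1 equiv), CH2Cl2, 0 °C, quenched with aq NaHCO3 at full conversion
Reagents that add atoms: none
Why: In this benzylic SN1 cycloetherification, known for 7-hydroxy-dibenzylbutanediol lignans, the acid ionises only the p-alkoxybenzylic alcohol, the C5 hydroxyl closes the five-membered ring (the C3 hydroxymethyl could only give an oxetane), and the aryl group settles trans to the C3 substituent, so both carbinol epimers converge on (2R).

**Step 11**
Reactants: 16 4-hydroxybenzoic acid
Product: 17 4-benzyloxybenzoic acid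
Conditions: BnBr (1.1 equiv), KOH (2.5 equiv), EtOH/H2O, reflux; aq HCl
Reagents that add atoms: benzyl bromide, BrCc1ccccc1
Why: In a Williamson ether synthesis on the dianion the phenoxide is the better nucleophile in the protic medium, and any benzyl ester formed is saponified under the same conditions.

**Step 12**
Reactants: 15 di-O-benzyl-(−)-lariciresinol; 17 4-benzyloxybenzoic acid
Product: 18 [(2R,3S,4S)-2-(4-benzyloxy-3-methoxyphenyl)-4-(4-benzyloxy-3-methoxybenzyl)tetrahydrofuran-3-yl]methyl 4-benzyloxybenzoate
Conditions: N,N'-dicyclohexylcarbodiimide (DCC), 4-(dimethylamino)pyridine (cat.), CH2Cl2, 0 → 25 °C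
Reagents that add atoms: none
Why: Steglich esterification acylates the only free hydroxyl, a primary alcohol, under neutral conditions that do not ionise the 2-aryl tetrahydrofuran.

**Step 13**
Reactants: 18 tri-O-benzyl agastinol
Product: 19 agastinol
Conditions: H2 (1 atm), 10% Pd/C, EtOAc/EtOH, 25 °C, stopped after uptake of 3 equiv H2
Reagents that add atoms: none
Why: Catalytic hydrogenolysis cleaves aryl benzyl ethers much faster than the hindered cyclic benzylic C2–O1 ether, the alkyl benzoate is inert, and no stereocentre is touched.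

**Compound list**
1 | furfural | O=Cc1ccco1 | starting material
2 | 5-hydroxyfuran-2(5H)-one (racemic) | O=C1C=CC(O)O1 | intermediate
3 | (+)-menthol, (1S,2R,5S) | CC(C)[C@H]1CC[C@H](C)C[C@@H]1O | starting material
4 | (5S)-5-[(+)-menthyloxy]furan-2(5H)-one | O=C1C=C[C@@H](O[C@H]2C[C@@H](C)CC[C@@H]2C(C)C)O1 | intermediate
5 | vanillin | COc1cc(C=O)ccc1O | starting material
6 | 4-benzyloxy-3-methoxybenzaldehyde | COc1cc(C=O)ccc1OCc1ccccc1 | intermediate
7 | O-benzylvanillin bis(phenylthio)acetal | COc1cc(C(Sc2ccccc2)Sc2ccccc2)ccc1OCc1ccccc1 | intermediate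
8 | (4-benzyloxy-3-methoxyphenyl)methanol | COc1cc(CO)ccc1OCc1ccccc1 | intermediate
9 | 4-benzyloxy-3-methoxybenzyl bromide | COc1cc(CBr)ccc1OCc1ccccc1 | intermediate
10 | lithiated dithioacetal (not isolated) | [Li]C(Sc1ccccc1)(Sc1ccccc1)c1ccc(OCc2ccccc2)c(OC)c1 | intermediate
11 | lithium lactone enolate, 4,5-trans (not isolated) | [Li]OC1=C[C@H](C(Sc2ccccc2)(Sc2ccccc2)c2ccc(OCc3ccccc3)c(OC)c2)[C@@H](O[C@H]2C[C@@H](C)CC[C@@H]2C(C)C)O1 | intermediate
12 | (3S,4S,5S) trans,trans dithioacetal lactone | O=C1[C@@H](Cc2ccc(OCc3ccccc3)c(OC)c2)[C@H](C(Sc2ccccc2)(Sc2ccccc2)c2ccc(OCc3ccccc3)c(OC)c2)[C@@H](O[C@H]2C[C@@H](C)CC[C@@H]2C(C)C)O1 | intermediate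
13 | (3S,4S,5S) keto lactone | O=C1[C@@H](Cc2ccc(OCc3ccccc3)c(OC)c2)[C@H](C(=O)c2ccc(OCc3ccccc3)c(OC)c2)[C@@H](O[C@H]2C[C@@H](C)CC[C@@H]2C(C)C)O1 | intermediate
14 | (2S,3S) triol, carbinol epimers | OC(c1ccc(OCc2ccccc2)c(OC)c1)[C@H](CO)[C@@H](CO)Cc1ccc(OCc2ccccc2)c(OC)c1 | intermediate
15 | 4,4'-di-O-benzyl-(−)-lariciresinol, (2R,3S,4S) | COc1cc(C[C@@H]2CO[C@@H](c3ccc(OCc4ccccc4)c(OC)c3)[C@@H]2CO)ccc1OCc1ccccc1 | intermediate
16 | 4-hydroxybenzoic acid | O=C(O)c1ccc(O)cc1 | starting material
17 | 4-benzyloxybenzoic acid | O=C(O)c1ccc(OCc2ccccc2)cc1 | intermediate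
18 | tri-O-benzyl agastinol, (2R,3S,4S) | COc1cc(C[C@@H]2CO[C@@H](c3ccc(OCc4ccccc4)c(OC)c3)[C@@H]2COC(=O)c2ccc(OCc3ccccc3)cc2)ccc1OCc1ccccc1 | intermediate
19 | agastinol, (2R,3S,4S) | COc1cc(C[C@@H]2CO[C@@H](c3ccc(O)c(OC)c3)[C@@H]2COC(=O)c2ccc(O)cc2)ccc1O | target

**Step count**
Total step count: 13.
Longest linear sequence: 9 steps (5 → 6 → 8 → 9 → 12 → 13 → 14 → 15 → 18 → 19; steps 3, 5, 6, 7, 8, 9, 10, 12, 13).

**Steps most likely to fail**

Step 10.
- The risk is repeated acid re-ionisation of the ring-closed product. This would let Friedel–Crafts capture of the benzylic cation by the pendant guaiacyl ring drain material irreversibly. A second risk is an incomplete preference for the 2,3-trans arrangement.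
- The fallback sets out from 14 and returns at 15. It generates the cation once only, in a base-buffered medium.
- The two primary hydroxyls are silylated selectively (tert-butyldimethylsilyl chloride, imidazole, CH2Cl2, 0 °C) to the bis(silyl ether) carbinol F2.
- Mesylation of the remaining benzylic alcohol (MsCl, Et3N, CH2Cl2, −20 → 0 °C) gives a mesylate that ionises spontaneously. The C5 silyl ether oxygen closes the ring with loss of its silyl group to give the C3-silyloxymethyl tetrahydrofuran F3.
- Bu4NF in THF then frees 15.

Step 7.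
- The risk is sluggish alkylation of the hindered enolate, so that proton transfer or decay of the labile bromide overtakes the second bond formation.
- The fallback sets out from 7 and 4 and returns at 12. It separates the two C–C bond formations.
- The conjugate addition is quenched at −78 °C with aq NH4Cl and the 4,5-trans conjugate adduct F1 is isolated and purified.
- Its enolate is regenerated on its own with LiN(SiMe3)2 in THF/DMPU at −78 °C and alkylated with freshly made 9. The attack is again anti to the dithioacetal-bearing group.

Step 13.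
- The risk is over-hydrogenolysis, that is reductive opening of the benzylic C2–O1 bond alongside removal of the benzyl ethers.
- The fallback sets out from 13 and returns at 19. It debenzylates before any benzylic C–O single bond of the skeleton exists.
- H2 and Pd/C in EtOAc on 13, whose electron-rich aryl ketone reduces slowly, should give the bisphenol keto lactone F4.
- Excess LiAlH4 in THF then gives the phenolic triol F5.
- A trace of camphor-10-sulfonic acid in THF closes C2–O1 through quinone-methide-type ionisation to (−)-lariciresinol F6.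
- A chemoselective Mitsunobu esterification with unprotected 16 (PPh3, diisopropyl azodicarboxylate, THF, 0 °C) gives 19 directly. Only the aliphatic hydroxyl is activated on phosphorus, and only the carboxylic acid is acidic enough to act as the nucleophile, so the primary alcohol alone is acylated.

**Further compounds**
F1 | step 7 | (4S,5S)-4-[(4-benzyloxy-3-methoxyphenyl)bis(phenylthio)methyl]-5-[(+)-menthyloxy]dihydrofuran-2(3H)-one | O=C1C[C@H](C(Sc2ccccc2)(Sc2ccccc2)c2ccc(OCc3ccccc3)c(OC)c2)[C@@H](O[C@H]2C[C@@H](C)CC[C@@H]2C(C)C)O1
F2 | step 10 | 1,4-bis(tert-butyldimethylsilyl) ether of triol 14 | OC(c1ccc(OCc2ccccc2)c(OC)c1)[C@H](CO[Si](C)(C)C(C)(C)C)[C@@H](CO[Si](C)(C)C(C)(C)C)Cc1ccc(OCc2ccccc2)c(OC)c1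
F3 | step 10 | tert-butyldimethylsilyl ether of 15 | COc1cc(C[C@@H]2CO[C@@H](c3ccc(OCc4ccccc4)c(OC)c3)[C@@H]2CO[Si](C)(C)C(C)(C)C)ccc1OCc1ccccc1
F4 | step 13 | (3S,4S,5S)-3-(4-hydroxy-3-methoxybenzyl)-4-(4-hydroxy-3-methoxybenzoyl)-5-[(+)-menthyloxy]dihydrofuran-2(3H)-one | O=C1[C@@H](Cc2ccc(O)c(OC)c2)[C@H](C(=O)c2ccc(O)c(OC)c2)[C@@H](O[C@H]2C[C@@H](C)CC[C@@H]2C(C)C)O1
F5 | step 13 | (2S,3S)-2-[hydroxy(4-hydroxy-3-methoxyphenyl)methyl]-3-(4-hydroxy-3-methoxybenzyl)butane-1,4-diol (carbinol epimers) | OC(c1ccc(O)c(OC)c1)[C@H](CO)[C@@H](CO)Cc1ccc(O)c(OC)c1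
F6 | step 13 | (−)-lariciresinol, (2R,3S,4S) | COc1cc(C[C@@H]2CO[C@@H](c3ccc(O)c(OC)c3)[C@@H]2CO)ccc1O
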